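(All runs stem from a simulated flask for substances that don't exist; the scatter is artificial.)

Begin with the easy step: the left-handed product curves are nearly straight, so a slope near the asked conversion can stand for a rate.

all flasks: left-handed substrate 0.70 M; right-handed substrate 0.70 M
- Saturday's: solid reagent 0.77 M; free catalyst 1.8 mM; run made earlier
- Monday's: solid reagent 0.77 M; free catalyst 7 mM; run made earlier
- flask: solid reagent 0.770 M; free catalyst 3.5 mM

| run | time / d | left-handed product / % | left-handed substrate / % |
|---|---|---|---|
| Saturday's | 0.833 | 0.2 | 47.9 |
| Saturday's | 2.00 | 4.8 | 47.3 |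
| Saturday's | 4.00 | 11.6 | 39.5 |
| Saturday's | 6.00 | 16.0 | 35.1 |
| Saturday's | 8.00 | 23.5 | 26.6 |
| Saturday's | 12.0 | 36.3 | 13.0 |
| Saturday's | 15.0 | 40.3 | 6.0 |
| Monday's | 2.08 | 10.0 | 40.1 |
| Monday's | 4.00 | 22.0 | 25.1 |
| Monday's | 6.00 | 37.2 | 12.8 |
| Monday's | 8.00 | 46.5 | 5.6 |
| Monday's | 10.0 | 48.7 | 2.3 |
| Monday's | 12.0 | 50.0 | 0 |
| Monday's | 15.0 | 48.7 | 2.1 |

(scatter of a reading: 1 percentage point)

- free catalyst is single-handed; left-handed substrate and right-handed substrate are mirror images of each other, charged as a racemate, each of them at the stated concentration
- given per volume of solution although it is solid: solid reagent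
- at the start none of the solid reagent is in solution

* factor on the rate of making left-handed product when 20 % of the left-handed substrate and right-handed substrate together are converted if free catalyst is charged twice over
* factor on the rate when 20 % of the left-handed substrate and right-handed substrate together are converted if free catalyst is charged at 0.40 mM instead

Saturday's run climbs 0.0298 d⁻¹, as a fraction of the two substrates charged, from 4.00 d to 8.00 d. Monday's run, from 2.08 d to 6.00 d, climbs 0.0694 d⁻¹.

Now take the time per unit of left-handed product, which is the inverse of the rate, and suppose it is two waits in a row, one that catalyst shortens and one that it doesn't. The rate then goes as the loading over the loading plus a half-rate loading. The two slopes put that at 5.99 mM, which gives 1.46 and 0.170 for the flask.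

The weak link is Monday's slope, whose stretch runs to 37.2 % product, past the asked 20 %. Stop it at 4.00 d, where product is 22.0 %, so that both runs cover nearly the same range. Monday's slope becomes 0.0625 d⁻¹, and the half-rate loading reads 4.31 mM, the charge at which the two waits are equal. This is a reading and carries the scatter. I commit to 1.38 and 0.190.

The forecast, which sees “catalyst parked off-cycle, perhaps as a dimer, or some other saturation”, stands higher than mine: 1.45 (1.28 to 1.65) and 0.26 (0.17 to 0.38).

The simulation gives 1.36 and 0.201, so the forecast's doubling factor is within tolerance and its ratio is 1.29 times too high.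

    partner + catalyst intermediate A → free catalyst + left-handed product (k = 6.00 L mol⁻¹ h⁻¹)
    solid reagent ⇌ partner, rate k2*(cs2 - [partner]) while solid is left; crystals form when [partner] > cs2 (solubility = 0.380 M, k = 0.0170 h⁻¹)
    free catalyst + left-handed substrate ⇌ catalyst intermediate A (K = 13.0 L mol⁻¹, k = 81.0 L mol⁻¹ h⁻¹)
    partner + catalyst intermediate B → free catalyst + right-handed product (k = 0.270 L mol⁻¹ h⁻¹)
    free catalyst + right-handed substrate ⇌ catalyst intermediate B (K = 0.810 L mol⁻¹, k = 2500 L mol⁻¹ h⁻¹)

You can use the half-rate loading on the flask: the share of the time per unit of product that catalyst shortens comes to 0.552, and at 0.40 mM that share comes to 0.915. In the flask at 12.0 d, free catalyst meets left-handed substrate at 0.0025 of the rate at which it meets right-handed substrate, forward steps alone. Yet that flask then holds 0.422 % right-handed product against 46.1 % left-handed product.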